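**Retrosynthetic overview**
- Target 14 is a (4S)-4-phenylchroman-2-one. Ring A (C4a, C5, C6, C7, C8, C8a) is a phloroglucinol carrying the C8 ketone, and ring B (O1, C2, C3, C4, C4a, C8a) is the lactone.
- Feature used: C4 is attached to C4a, the carbon ortho to the C8a oxygen, and the other neighbour of C8a is C8 with its ketone. The C4–C4a bond is therefore cut as a retro-aromatic-Claisen to an (E)-cinnamyl ether on the C8a oxygen. The ether and ketone oxygens form a two-point site for a chiral Lewis acid, and C4a is the only free ortho carbon.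
- Ring B is opened at O1–C2. C3 and C2 are the two vinyl carbons of the Claisen product (anti-Markovnikov hydration, then alcohol, lactol, lactone). The C5 and C7 oxygens are carried as benzyl ethers.
- The cinnamyl ether comes from phloroglucinol by C-acylation, double O-benzylation and O-cinnamylation.
- Ring order: ring A is bought, and ring B is the only ring made (step 6).

Key step: step 4

Assumption: the ligand acts according to a quadrant model of the square-planar chelate, in which the oxazoline phenyl group next to the bound ether oxygen blocks one arene face. Both ligand enantiomers are equally available, and the one that leads to (S)-8 is assigned by the first run.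

**Step 1**
Reactants: 1 phloroglucinol; 2 3-(4-methoxyphenyl)propanoic acid
Product: 3 3-(4-methoxyphenyl)-1-(2,4,6-trihydroxyphenyl)propan-1-one
Conditions: BF3·OEt2 (as medium), 85 °C; then aq NaOAc
Reagents that add atoms: none
Why: Friedel–Crafts acylation in which BF3 activates the acid, the symmetric and very electron-rich phloroglucinol is acylated only once because the new ketone deactivates it, and the anisole ring of 2 is too weak a nucleophile to compete (its closure to an indanone would have to occur meta to OMe).

**Step 2**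
Reactants: 3 3-(4-methoxyphenyl)-1-(2,4,6-trihydroxyphenyl)propan-1-one
Product: 4 1-[2,4-bis(benzyloxy)-6-hydroxyphenyl]-3-(4-methoxyphenyl)propan-1-one
Conditions: BnBr (2.05 equiv), K2CO3 (2.2 equiv), DMF, rt to 50 °C
Reagents that add atoms: benzyl bromide, BrCc1ccccc1
Why: Williamson ether synthesis in which the para hydroxyl and one ortho hydroxyl are alkylated, while the last ortho hydroxyl is held in a strong hydrogen bond to the ketone and stays free when the bromide is limited to two equivalents.

**Step 3**
Reactants: 4 1-[2,4-bis(benzyloxy)-6-hydroxyphenyl]-3-(4-methoxyphenyl)propan-1-one; 5 (E)-cinnamyl bromide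
Product: 6 1-[2,4-bis(benzyloxy)-6-[(E)-cinnamyloxy]phenyl]-3-(4-methoxyphenyl)propan-1-one
Conditions: 5 (1.2 equiv), K2CO3 (2 equiv), DMF, rt to 40 °C
Reagents that add atoms: none
Why: Williamson ether synthesis (SN2 at the primary allylic carbon) in which carbonate in DMF breaks the hydrogen bond, the reactive bromide alkylates the phenoxide at oxygen with the E geometry kept, and the temperature lies far below that of a thermal Claisen shift.

**Step 4**
Reactants: 6 1-[2,4-bis(benzyloxy)-6-[(E)-cinnamyloxy]phenyl]-3-(4-methoxyphenyl)propan-1-one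
Product: 8 1-[2,4-bis(benzyloxy)-6-hydroxy-5-[(1S)-1-phenylprop-2-en-1-yl]phenyl]-3-(4-methoxyphenyl)propan-1-one, via ortho-dienone 7 (not isolated)
Conditions: Cu(OTf)2 (10 mol %), Ph-box = 2,2'-(propane-2,2-diyl)bis(4-phenyl-4,5-dihydro-1,3-oxazole) (11 mol %, enantiomer chosen for (S)-8), 4 Å MS, CH2Cl2, −20 °C to rt
Reagents that add atoms: none
Why: Proposed new method: the Cu(OTf)2–bis(oxazoline) complex (divalent copper) should bind the cinnamyl ether oxygen and the ketone oxygen of 6 in a six-membered chelate, weaken the O–CH2 bond and let the concerted [3,3] shift (aromatic Claisen rearrangement) run far below its thermal threshold to ortho-dienone 7, which enolises to phenol 8. The closest known reaction type is the chiral-Lewis-acid-catalysed enantioselective Claisen rearrangement of two-point-binding substrates, shown for 2-alkoxycarbonyl allyl vinyl ethers and for allyl 2-naphthyl ethers with an ortho carbonyl group, but not for a monocyclic phloroglucinol ketone or a cinnamyl terminus. No ring is closed; only the C4–C4a bond forms and the C8a hydroxyl is set free. C4 is the only lasting stereocentre: the E geometry places the phenyl group pseudo-equatorial in the chair, so its configuration follows from the arene face that the allyl terminus reaches, and that face is chosen by the oxazoline phenyl group next to the bound ether oxygen. Regioselectivity is secured by the substrate, since one ortho carbon (C8) carries the ketone and only C4a is open. The step also needs the concerted path to outrun ionisation to a cinnamyl cation, which the tight chelate, the weakly polar solvent, the low temperature and the acid-free medium should favour.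

**Step 5**
Reactants: 8 1-[2,4-bis(benzyloxy)-6-hydroxy-5-[(1S)-1-phenylprop-2-en-1-yl]phenyl]-3-(4-methoxyphenyl)propan-1-one
Product: 10 1-[2,4-bis(benzyloxy)-6-hydroxy-5-[(1S)-3-hydroxy-1-phenylpropyl]phenyl]-3-(4-methoxyphenyl)propan-1-one, via pinacol boronate 9 (not isolated)
Conditions: HBpin (2.5 equiv), [Ir(cod)Cl]2 (1.5 mol %), dppm (3 mol %), THF, rt; then NaBO3·4H2O, THF/H2O, 0 °C to rt
Reagents that add atoms: pinacolborane, CC1(C)OBOC1(C)C (its boron and pinacolate stay in 9 only); sodium perborate, [Na+].[O-]OB=O (gives the hydroxyl oxygen of 10)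
Why: Iridium-catalysed anti-Markovnikov hydroboration of a monosubstituted alkene followed by boronate oxidation, in which pinacolborane leaves the hindered, electron-rich aryl ketone alone (a free borane would not), boron goes to the terminal carbon for steric reasons, perborate oxidises the C–B bond under mild conditions, any O–Bpin formed at the phenol is hydrolysed in the same work-up, and C4 is not touched.

**Step 6**
Reactants: 10 1-[2,4-bis(benzyloxy)-6-hydroxy-5-[(1S)-3-hydroxy-1-phenylpropyl]phenyl]-3-(4-methoxyphenyl)propan-1-one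
Product: 13 (4S)-5,7-bis(benzyloxy)-8-[3-(4-methoxyphenyl)propanoyl]-4-phenylchroman-2-one, via hydroxy aldehyde 11 (not isolated), via chroman-2-ol 12 (not isolated)
Conditions: pyridinium chlorochromate [C5H5NH][CrO3Cl] (3 equiv), NaOAc, 4 Å MS, CH2Cl2, rt
Reagents that add atoms: none
Why: Chlorochromate oxidation of the primary alcohol to aldehyde 11, which the C8a phenol closes to the six-membered lactol 12, which is oxidised again to the lactone; this is the established way from chroman-2-ols to 3,4-dihydrocoumarins and does not involve C4.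

**Step 7**
Reactants: 13 (4S)-5,7-bis(benzyloxy)-8-[3-(4-methoxyphenyl)propanoyl]-4-phenylchroman-2-one
Product: 14 (4S)-5,7-dihydroxy-8-[3-(4-methoxyphenyl)propanoyl]-4-phenylchroman-2-one (target)
Conditions: H2 (1 atm), 10% Pd/C, EtOAc, rt
Reagents that add atoms: none
Why: Catalytic hydrogenolysis of the two aryl benzyl ethers, in which the electron-rich aryl ketone, the aryl methyl ether and the lactone are inert at one atmosphere, C4 has no benzylic C–O bond to lose, and the non-nucleophilic solvent prevents opening of the aryl ester and its re-closure on the C5 hydroxyl.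

**Compound list**
1 | phloroglucinol | Oc1cc(O)cc(O)c1 | starting material
2 | 3-(4-methoxyphenyl)propanoic acid | COc1ccc(CCC(=O)O)cc1 | starting material
3 | 3-(4-methoxyphenyl)-1-(2,4,6-trihydroxyphenyl)propan-1-one | COc1ccc(CCC(=O)c2c(O)cc(O)cc2O)cc1 | intermediate
4 | 1-[2,4-bis(benzyloxy)-6-hydroxyphenyl]-3-(4-methoxyphenyl)propan-1-one | COc1ccc(CCC(=O)c2c(O)cc(OCc3ccccc3)cc2OCc2ccccc2)cc1 | intermediate
5 | (E)-cinnamyl bromide | BrC/C=C/c1ccccc1 | starting material
6 | 1-[2,4-bis(benzyloxy)-6-[(E)-cinnamyloxy]phenyl]-3-(4-methoxyphenyl)propan-1-one | COc1ccc(CCC(=O)c2c(OCc3ccccc3)cc(OCc3ccccc3)cc2OC/C=C/c2ccccc2)cc1 | intermediate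
7 | (6R)-3,5-bis(benzyloxy)-2-[3-(4-methoxyphenyl)propanoyl]-6-[(1R)-1-phenylprop-2-en-1-yl]cyclohexa-2,4-dien-1-one (ortho-dienone, not isolated) | C=C[C@H]([C@H]1C(=O)C(C(=O)CCc2ccc(OC)cc2)=C(OCc2ccccc2)C=C1OCc1ccccc1)c1ccccc1 | intermediate
8 | 1-[2,4-bis(benzyloxy)-6-hydroxy-5-[(1S)-1-phenylprop-2-en-1-yl]phenyl]-3-(4-methoxyphenyl)propan-1-one | C=C[C@H](c1c(OCc2ccccc2)cc(OCc2ccccc2)c(C(=O)CCc2ccc(OC)cc2)c1O)c1ccccc1 | intermediate
9 | 1-[2,4-bis(benzyloxy)-6-hydroxy-5-[(1S)-1-phenyl-3-(4,4,5,5-tetramethyl-1,3,2-dioxaborolan-2-yl)propyl]phenyl]-3-(4-methoxyphenyl)propan-1-one (pinacol boronate, not isolated) | CC1(C)OB(CC[C@H](c2c(OCc3ccccc3)cc(OCc3ccccc3)c(C(=O)CCc3ccc(OC)cc3)c2O)c2ccccc2)OC1(C)C | intermediate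
10 | 1-[2,4-bis(benzyloxy)-6-hydroxy-5-[(1S)-3-hydroxy-1-phenylpropyl]phenyl]-3-(4-methoxyphenyl)propan-1-one | OCC[C@H](c1c(OCc2ccccc2)cc(OCc2ccccc2)c(C(=O)CCc2ccc(OC)cc2)c1O)c1ccccc1 | intermediate
11 | (3S)-3-[4,6-bis(benzyloxy)-2-hydroxy-3-[3-(4-methoxyphenyl)propanoyl]phenyl]-3-phenylpropanal (hydroxy aldehyde, not isolated) | O=CC[C@H](c1c(OCc2ccccc2)cc(OCc2ccccc2)c(C(=O)CCc2ccc(OC)cc2)c1O)c1ccccc1 | intermediate
12 | 1-[(4S)-5,7-bis(benzyloxy)-2-hydroxy-4-phenylchroman-8-yl]-3-(4-methoxyphenyl)propan-1-one (chroman-2-ol, both C2 epimers, not isolated) | COc1ccc(CCC(=O)c2c(OCc3ccccc3)cc(OCc3ccccc3)c3c2OC(O)C[C@H]3c2ccccc2)cc1 | intermediate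
13 | (4S)-5,7-bis(benzyloxy)-8-[3-(4-methoxyphenyl)propanoyl]-4-phenylchroman-2-one | COc1ccc(CCC(=O)c2c(OCc3ccccc3)cc(OCc3ccccc3)c3c2OC(=O)C[C@H]3c2ccccc2)cc1 | intermediate
14 | (4S)-5,7-dihydroxy-8-[3-(4-methoxyphenyl)propanoyl]-4-phenylchroman-2-one | COc1ccc(CCC(=O)c2c(O)cc(O)c3c2OC(=O)C[C@H]3c2ccccc2)cc1 | target

**Total step count:** 7. **Longest linear sequence:** 7 steps (1 to 14).

**Steps most likely to fail**

**Step 4 (proposed new method).**
- What may go wrong:
  - The copper-bound ether may ionise to a cinnamyl cation and a phenoxide, and these may recombine without regio- or face control.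
  - The ketone is flanked by two ortho alkoxy groups and twisted out of the ring plane, so it may chelate weakly, or chelate unproductively with the neighbouring benzyloxy oxygen.
  - Facial discrimination may be poor.
  - The freed ortho-hydroxy ketone may hold the copper and slow turnover.
- Fallback (known chemistry, from 6 back to 8):
  - Compound 6 is heated in N,N-diethylaniline at about 190 °C (thermal aromatic Claisen rearrangement) to give the racemic 1-phenylallyl phenol F1.
  - Acylation with (1S)-camphanic chloride (Et3N, DMAP, CH2Cl2) gives the (S)-configured camphanate F2 and its (R)-configured diastereomer F3. These are separated by crystallisation or chromatography, and a crystal structure can fix the configuration of C4.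
  - Methanolysis of F2 (K2CO3, MeOH, rt) returns 8.

**Step 5.**
- What may go wrong:
  - Metal-hydride chain walking may move the double bond into conjugation with the two aryl groups and so erase C4.
  - The ketone may be reduced by the boron hydride.
  - Dakin-type cleavage of the ortho-hydroxy aryl ketone may occur during the oxidative work-up.
- Fallback (from 8 back to 10): boron is replaced by silicon.
  - Platinum-catalysed hydrosilylation of 8 with HSiMe(OEt)2 and the Karstedt catalyst Pt2[(CH2=CHSiMe2)2O]3 (zerovalent platinum) in toluene at rt is inert towards ketones. It should give the terminal diethoxy(methyl)silane F4.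
  - Tamao oxidation (H2O2, KF, KHCO3, THF/MeOH, rt, close to neutral) then gives 10.

**Step 6.**
- What may go wrong:
  - The chelated, hindered phenol may add only slowly to the aldehyde, so the oxidation stalls before the lactol stage.
  - Chromium may attack the electron-rich ring or the benzylic positions on prolonged exposure.
- Fallback (from 10 back to 13): oxidation level and ring closure are separated.
  - Parikh–Doering oxidation (SO3·pyridine, DMSO, Et3N) takes 10 to aldehyde 11.
  - Pinnick oxidation (NaClO2, NaH2PO4, 2-methyl-2-butene, t-BuOH/H2O) gives the carboxylic acid F5.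
  - Carbodiimide lactonisation (EDC·HCl, DMAP, CH2Cl2) closes ring B to 13.

**Further compounds**
F1 | step 4 | racemic 1-[2,4-bis(benzyloxy)-6-hydroxy-5-(1-phenylprop-2-en-1-yl)phenyl]-3-(4-methoxyphenyl)propan-1-one | C=CC(c1c(OCc2ccccc2)cc(OCc2ccccc2)c(C(=O)CCc2ccc(OC)cc2)c1O)c1ccccc1
F2 | step 4 | (1S,4R)-camphanate of the phenol 8, (S) at the 1-phenylallyl carbon | C=C[C@H](c1c(OCc2ccccc2)cc(OCc2ccccc2)c(C(=O)CCc2ccc(OC)cc2)c1OC(=O)[C@@]12CC[C@@](C)(C(=O)O1)C2(C)C)c1ccccc1
F3 | step 4 | (1S,4R)-camphanate of the enantiomer of 8, (R) at the 1-phenylallyl carbon | C=C[C@@H](c1c(OCc2ccccc2)cc(OCc2ccccc2)c(C(=O)CCc2ccc(OC)cc2)c1OC(=O)[C@@]12CC[C@@](C)(C(=O)O1)C2(C)C)c1ccccc1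
F4 | step 5 | 1-[2,4-bis(benzyloxy)-5-[(1S)-3-[diethoxy(methyl)silyl]-1-phenylpropyl]-6-hydroxyphenyl]-3-(4-methoxyphenyl)propan-1-one | CCO[Si](C)(OCC)CC[C@H](c1c(OCc2ccccc2)cc(OCc2ccccc2)c(C(=O)CCc2ccc(OC)cc2)c1O)c1ccccc1
F5 | step 6 | (3S)-3-[4,6-bis(benzyloxy)-2-hydroxy-3-[3-(4-methoxyphenyl)propanoyl]phenyl]-3-phenylpropanoic acid | OC(=O)C[C@H](c1c(OCc2ccccc2)cc(OCc2ccccc2)c(C(=O)CCc2ccc(OC)cc2)c1O)c1ccccc1
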